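**Retrosynthetic overview**
- Target ⇒ bromoethyl decalin acetate + 3-bromobutenolide: the side-chain CH2–C(butenolide) bond is made last by nickel-catalysed reductive coupling.
- Bromoethyl decalin acetate ⇒ decalin carbaldehyde lacking the C-1 methyl: equatorial enolate methylation sets the quaternary centre, then reduction and acetylation.
- Decalin carbaldehyde ⇒ acyclic dienal: one enantioselective organo-SOMO radical-cation bicyclisation. Ring A closes first (radical C1–C8a bond), ring B second (C4a–C5 bond), and an allylsilane ends the cascade as the exocyclic methylene.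
- Dienal ⇒ hex-5-en-1-yne + oxirane + 2,3-dihydrofuran + one-carbon reagents: the E alkene comes from zirconium-catalysed methylalumination, the Z allylsilane from a stereospecific dihydrofuran ring opening, the aldehyde from hydroformylation.

Assumption: the (2R,5R) imidazolidinone leaves the Re face of the enamine radical cation open, which gives the (1S,8aR) series drawn; if the sense is the reverse, the (2S,5S) catalyst is used and nothing else changes.

Locants for bicyclic compounds are those of the decahydronaphthalene names.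

**Step 1**
Reactants: 1 hex-5-en-1-yne; 2 oxirane
Product: 5 (3E)-4-methylocta-3,7-dien-1-ol, via alkenylalane 3 (not isolated), via lithium alkenylalanate 4 (not isolated)
Conditions: Me3Al (1.5 equiv), (C5H5)2ZrCl2 (20 mol%), CH2Cl2, 0 °C → rt; volatiles removed in vacuo; n-BuLi, hexane/THF, 0 °C; 2, 0 °C → rt; H2O
Reagents that add atoms: trimethylaluminium, C[Al](C)C
Why: Zirconium-catalysed methylalumination (Negishi carboalumination) adds Me and Al syn across the terminal alkyne with Al on the terminal carbon, leaving the far less reactive monosubstituted alkene alone, and the alanate formed with n-BuLi opens oxirane with retention at the alkenyl carbon, so the hydroxyethyl arm ends cis to methyl and trans to the butenyl chain (E alkene).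

**Step 2**
Reactants: 5 (3E)-4-methylocta-3,7-dien-1-ol
Product: 6 (5E)-8-iodo-5-methylocta-1,5-diene
Conditions: I2, PPh3, imidazole, CH2Cl2, 0 °C → rt
Reagents that add atoms: iodine, II
Why: Appel-type (Garegg–Samuelsson) iodination of a primary alcohol under neutral conditions; the alkene geometry is untouched.

**Step 3**
Reactants: 6 (5E)-8-iodo-5-methylocta-1,5-diene; 7 2,3-dihydrofuran
Product: 9 5-[(3E)-4-methylocta-3,7-dien-1-yl]-2,3-dihydrofuran, via 5-lithio-2,3-dihydrofuran 8 (not isolated)
Conditions: 7, t-BuLi, THF, −78 → 0 °C; then 6, THF, −30 °C → rt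
Reagents that add atoms: none
Why: Substitution of a primary iodide by the α-lithiated enol ether (C-alkylation); the acid-labile enol ether 9 is carried on without contact with acid.

**Step 4**
Reactants: 9 5-[(3E)-4-methylocta-3,7-dien-1-yl]-2,3-dihydrofuran
Product: 10 (3Z,7E)-8-methyl-4-[(trimethylsilyl)methyl]dodeca-3,7,11-trien-1-ol
Conditions: Me3SiCH2MgCl (3 equiv), NiCl2(PPh3)2 (5 mol%), benzene, reflux; then H2O
Reagents that add atoms: (trimethylsilyl)methylmagnesium chloride, C[Si](C)(C)C[Mg]Cl
Why: Nickel-catalysed cross-coupling of the cyclic enol ether C–O bond with a Grignard reagent (Wenkert–Kocienski ring opening, Kumada type) goes with retention at the alkenyl carbon, so CH2SiMe3 replaces oxygen cis to the hydroxyethyl arm and the Z allylsilane results; the reagent has no β-hydrogen, so the other alkenes are not isomerised.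

**Step 5**
Reactants: 10 (3Z,7E)-8-methyl-4-[(trimethylsilyl)methyl]dodeca-3,7,11-trien-1-ol
Product: 11 (5E,9Z)-12-bromo-5-methyl-9-[(trimethylsilyl)methyl]dodeca-1,5,9-triene
Conditions: CBr4, PPh3, 2,6-lutidine, CH2Cl2, 0 °C
Reagents that add atoms: tetrabromomethane, BrC(Br)(Br)Br
Why: Appel bromination of the primary alcohol; the buffered, acid-free medium spares the allylsilane.

**Step 6**
Reactants: 11 (5E,9Z)-12-bromo-5-methyl-9-[(trimethylsilyl)methyl]dodeca-1,5,9-triene
Product: 12 (6E,10Z)-13-bromo-6-methyl-10-[(trimethylsilyl)methyl]trideca-6,10-dienal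
Conditions: CO/H2 (1:1, 10 bar), Rh(acac)(CO)2 (1 mol%), BiPhePhos (2 mol%), toluene, 60 °C
Reagents that add atoms: carbon monoxide, [C-]#[O+]
Why: Linear-selective rhodium-catalysed hydroformylation acts only on the monosubstituted terminal alkene; the two trisubstituted alkenes, the allylsilane and the primary bromide are inert under these conditions.

**Step 7**
Reactants: 12 (6E,10Z)-13-bromo-6-methyl-10-[(trimethylsilyl)methyl]trideca-6,10-dienal
Product: 14 (1S,4aR,5R,8aR)-5-(2-bromoethyl)-4a-methyl-6-methylidenedecahydronaphthalene-1-carbaldehyde, via enamine 13 (not isolated)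
Conditions: (2R,5R)-5-benzyl-2-tert-butyl-3-methylimidazolidin-4-one·CF3CO2H (20 mol%), (NH4)2Ce(NO3)6 (2.2 equiv), NaHCO3 (2 equiv), H2O (2 equiv), 1,2-dimethoxyethane, −20 °C
Reagents that add atoms: water, O
Why: Proposed new method: enamine 13 is oxidised by tetravalent cerium to a 3π-electron radical cation whose open Re face adds 6-endo to the E-trisubstituted alkene through a chair with the iminium carbon equatorial (radical C1–C8a bond, fixing C-8a and the absolute sense), the tertiary radical (or the cation formed from it by a second oxidation) closes ring B through a second chair onto the Z allylsilane to give the trans-decalin with the C-5 arm equatorial, and loss of silicon from the β-silyl cation leaves the exocyclic methylene under bicarbonate buffering, with water hydrolysing the iminium to the aldehyde; the closest known reactions are organo-SOMO polyene cyclisations ended by arenes and the intramolecular organo-SOMO α-allylation of aldehydes by allylsilanes.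

**Step 8**
Reactants: 14 (1S,4aR,5R,8aR)-5-(2-bromoethyl)-4a-methyl-6-methylidenedecahydronaphthalene-1-carbaldehyde
Product: 16 (1R,4aS,5R,8aS)-5-(2-bromoethyl)-1,4a-dimethyl-6-methylidenedecahydronaphthalene-1-carbaldehyde, via potassium enolate 15 (not isolated)
Conditions: KN(SiMe3)2, THF, −78 °C; MeI, −78 → −20 °C
Reagents that add atoms: iodomethane, CI
Why: C-alkylation of the exocyclic aldehyde enolate: the axial 4a-methyl blocks the syn-axial trajectory, so MeI enters equatorially and the formyl group is pushed axial, cis to the angular methyl (the C-1 configuration of 14 is erased in the enolate and reset here); ring closure onto the bromoethyl arm is geometrically impossible because C-1 and C-5 are anti across the trans ring fusion.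

**Step 9**
Reactants: 16 (1R,4aS,5R,8aS)-5-(2-bromoethyl)-1,4a-dimethyl-6-methylidenedecahydronaphthalene-1-carbaldehyde
Product: 17 [(1R,4aS,5R,8aS)-5-(2-bromoethyl)-1,4a-dimethyl-6-methylidenedecahydronaphthalen-1-yl]methanol
Conditions: NaBH4, MeOH, 0 °C
Reagents that add atoms: none
Why: Borohydride reduction of the aldehyde; the primary bromide and the alkene do not react and no stereocentre changes.

**Step 10**
Reactants: 17 [(1R,4aS,5R,8aS)-5-(2-bromoethyl)-1,4a-dimethyl-6-methylidenedecahydronaphthalen-1-yl]methanol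
Product: 18 [(1R,4aS,5R,8aS)-5-(2-bromoethyl)-1,4a-dimethyl-6-methylidenedecahydronaphthalen-1-yl]methyl acetate
Conditions: Ac2O, pyridine, DMAP (cat.), CH2Cl2, rt
Reagents that add atoms: acetic anhydride, CC(=O)OC(C)=O
Why: DMAP-catalysed acylation of the neopentyl primary alcohol.

**Step 11**
Reactants: 18 [(1R,4aS,5R,8aS)-5-(2-bromoethyl)-1,4a-dimethyl-6-methylidenedecahydronaphthalen-1-yl]methyl acetate; 19 3-bromofuran-2(5H)-one
Product: 20 [(1R,4aS,5R,8aS)-1,4a-dimethyl-6-methylidene-5-[2-(2-oxo-2,5-dihydrofuran-3-yl)ethyl]decahydronaphthalen-1-yl]methyl acetate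
Conditions: NiBr2·(MeOCH2CH2OMe) (10 mol%), 4,4'-di-tert-butyl-2,2'-bipyridine (10 mol%), Zn dust (2 equiv), N,N-dimethylacetamide, rt
Reagents that add atoms: none
Why: Nickel-catalysed reductive cross-electrophile coupling (sp3–sp2): the alkenyl bromide adds to low-valent nickel, the primary alkyl radical formed from 18 by bromine abstraction is captured by the alkenylnickel species, and reductive elimination gives the α-alkyl butenolide without touching any stereocentre.

**Compound list**
1 | hex-5-en-1-yne | C#CCCC=C | starting material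
2 | oxirane | C1CO1 | starting material
3 | dimethyl[(1E)-2-methylhexa-1,5-dien-1-yl]alane (Al cis to the new methyl) | C[Al](C)/C=C(\C)CCC=C | intermediate (not isolated)
4 | lithium butyl(dimethyl)[(1E)-2-methylhexa-1,5-dien-1-yl]alanate | [Li+].CCCC[Al-](C)(C)/C=C(\C)CCC=C | intermediate (not isolated)
5 | (3E)-4-methylocta-3,7-dien-1-ol | OCC/C=C(\C)CCC=C | intermediate
6 | (5E)-8-iodo-5-methylocta-1,5-diene | ICC/C=C(\C)CCC=C | intermediate
7 | 2,3-dihydrofuran | C1=COCC1 | starting material
8 | 5-lithio-2,3-dihydrofuran | [Li]C1=CCCO1 | intermediate (not isolated)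
9 | 5-[(3E)-4-methylocta-3,7-dien-1-yl]-2,3-dihydrofuran | C=CCC/C(C)=C/CCC1=CCCO1 | intermediate
10 | (3Z,7E)-8-methyl-4-[(trimethylsilyl)methyl]dodeca-3,7,11-trien-1-ol | OCC/C=C(\C[Si](C)(C)C)CC/C=C(\C)CCC=C | intermediate
11 | (5E,9Z)-12-bromo-5-methyl-9-[(trimethylsilyl)methyl]dodeca-1,5,9-triene | BrCC/C=C(\C[Si](C)(C)C)CC/C=C(\C)CCC=C | intermediate
12 | (6E,10Z)-13-bromo-6-methyl-10-[(trimethylsilyl)methyl]trideca-6,10-dienal | BrCC/C=C(\C[Si](C)(C)C)CC/C=C(\C)CCCCC=O | intermediate
13 | (E)-enamine formed from 12 by condensation with (2R,5R)-5-benzyl-2-tert-butyl-3-methylimidazolidin-4-one (catalyst N-1 bonded to the former aldehyde carbon) | BrCC/C=C(\C[Si](C)(C)C)CC/C=C(\C)CCC/C=C/N1[C@@H](C(C)(C)C)N(C)C(=O)[C@H]1Cc2ccccc2 | intermediate (not isolated)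
14 | (1S,4aR,5R,8aR)-5-(2-bromoethyl)-4a-methyl-6-methylidenedecahydronaphthalene-1-carbaldehyde | C=C1CC[C@@H]2[C@@H](C=O)CCC[C@@]2(C)[C@@H]1CCBr | intermediate
15 | potassium enolate of 14 (exocyclic C=CH–OK at C-1; other stereocentres as in 14) | C=C1CC[C@@H]2C(=C[O-])CCC[C@@]2(C)[C@@H]1CCBr.[K+] | intermediate (not isolated)
16 | (1R,4aS,5R,8aS)-5-(2-bromoethyl)-1,4a-dimethyl-6-methylidenedecahydronaphthalene-1-carbaldehyde | C=C1CC[C@@H]2[C@](C)(C=O)CCC[C@@]2(C)[C@@H]1CCBr | intermediate
17 | [(1R,4aS,5R,8aS)-5-(2-bromoethyl)-1,4a-dimethyl-6-methylidenedecahydronaphthalen-1-yl]methanol | C=C1CC[C@@H]2[C@](C)(CO)CCC[C@@]2(C)[C@@H]1CCBr | intermediate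
18 | [(1R,4aS,5R,8aS)-5-(2-bromoethyl)-1,4a-dimethyl-6-methylidenedecahydronaphthalen-1-yl]methyl acetate | C=C1CC[C@@H]2[C@](C)(COC(C)=O)CCC[C@@]2(C)[C@@H]1CCBr | intermediate
19 | 3-bromofuran-2(5H)-one | O=C1OCC=C1Br | starting material
20 | [(1R,4aS,5R,8aS)-1,4a-dimethyl-6-methylidene-5-[2-(2-oxo-2,5-dihydrofuran-3-yl)ethyl]decahydronaphthalen-1-yl]methyl acetate | C=C1CC[C@@H]2[C@](C)(COC(C)=O)CCC[C@@]2(C)[C@@H]1CCC1=CCOC1=O | target

**Totals**
Total step count: 11. Longest linear sequence: 11 (the route is fully linear).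

**Steps most likely to fail**

Step 7 is the main risk. Ending an organo-SOMO polyene cascade with an allylsilane is untested, the oxidant may attack the allylsilane or the alkenes, and the enantioselectivity is only inferred from related cyclisations. The fallback replaces catalyst control by a bound auxiliary and an atom-transfer radical bicyclisation; it sets out from 12 and comes back at 14. Aldehyde 12 is oxidised (NaClO2, NaH2PO4, 2-methylbut-2-ene) to (6E,10Z)-13-bromo-6-methyl-10-[(trimethylsilyl)methyl]trideca-6,10-dienoic acid F1. Pivaloyl chloride/Et3N and lithiated (4R)-4-benzyl-1,3-oxazolidin-2-one convert it into (4R)-4-benzyl-3-[(6E,10Z)-13-bromo-6-methyl-10-[(trimethylsilyl)methyl]trideca-6,10-dienoyl]-1,3-oxazolidin-2-one F2. Enolisation (NaN(SiMe3)2, −78 °C) and N-bromosuccinimide give (4R)-4-benzyl-3-[(6E,10Z)-2,13-dibromo-6-methyl-10-[(trimethylsilyl)methyl]trideca-6,10-dienoyl]-1,3-oxazolidin-2-one F3, of which either C-2 epimer serves. With Yb(OTf)3 and Et3B/O2 at −78 °C the chelated α-acyl radical closes ring A on the face away from the benzyl group (the sense of the corresponding enolate alkylations), the tertiary radical closes ring B onto the allylsilane, and the β-silyl radical takes bromine from F3 to carry the chain. The resulting (4R)-4-benzyl-3-{[6-bromo-5-(2-bromoethyl)-4a-methyl-6-[(trimethylsilyl)methyl]decahydronaphthalen-1-yl]carbonyl}-1,3-oxazolidin-2-one F4 (ring configuration as in F5) loses bromotrimethylsilane on warming to give (4R)-4-benzyl-3-{[(1S,4aR,5R,8aR)-5-(2-bromoethyl)-4a-methyl-6-methylidenedecahydronaphthalen-1-yl]carbonyl}-1,3-oxazolidin-2-one F5. LiBH4 (THF/MeOH, 0 °C) removes the auxiliary to give [(1S,4aR,5R,8aR)-5-(2-bromoethyl)-4a-methyl-6-methylidenedecahydronaphthalen-1-yl]methanol F6, and Dess–Martin periodinane returns aldehyde 14.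

Step 8 may give O-methylation or too little facial selectivity at the hindered aldehyde enolate. The fallback builds the quaternary centre at the ester oxidation level, where equatorial alkylation next to an axial angular methyl is best established; it sets out from 14 and comes back at 17. Oxidation (NaClO2, NaH2PO4, 2-methylbut-2-ene) gives (1S,4aR,5R,8aR)-5-(2-bromoethyl)-4a-methyl-6-methylidenedecahydronaphthalene-1-carboxylic acid F7. Me3SiCHN2 in MeOH/toluene gives methyl (1S,4aR,5R,8aR)-5-(2-bromoethyl)-4a-methyl-6-methylidenedecahydronaphthalene-1-carboxylate F8. LiN(i-Pr)2 at −78 °C followed by MeI gives methyl (1R,4aS,5R,8aS)-5-(2-bromoethyl)-1,4a-dimethyl-6-methylidenedecahydronaphthalene-1-carboxylate F9, which i-Bu2AlH (CH2Cl2, −78 → 0 °C) reduces to alcohol 17 without touching the bromide.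

Step 11 may suffer from conjugate addition of the alkyl radical to the butenolide, or from homocoupling. The fallback is a polar two-electron coupling; it sets out from 18 and comes back at 20. Zinc dust with LiCl in THF at 50 °C inserts into the C–Br bond to give [(1R,4aS,5R,8aS)-5-[2-(bromozincio)ethyl]-1,4a-dimethyl-6-methylidenedecahydronaphthalen-1-yl]methyl acetate F10, which undergoes Negishi coupling with 19 (Pd(OAc)2 2 mol%, 2-dicyclohexylphosphino-2',6'-dimethoxybiphenyl 4 mol%, THF, rt) to give 20.

**Further compounds**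
F1 | step 7 | (6E,10Z)-13-bromo-6-methyl-10-[(trimethylsilyl)methyl]trideca-6,10-dienoic acid | BrCC/C=C(\C[Si](C)(C)C)CC/C=C(\C)CCCCC(=O)O
F2 | step 7 | (4R)-4-benzyl-3-[(6E,10Z)-13-bromo-6-methyl-10-[(trimethylsilyl)methyl]trideca-6,10-dienoyl]-1,3-oxazolidin-2-one | BrCC/C=C(\C[Si](C)(C)C)CC/C=C(\C)CCCCC(=O)N1[C@H](Cc2ccccc2)COC1=O
F3 | step 7 | (4R)-4-benzyl-3-[(6E,10Z)-2,13-dibromo-6-methyl-10-[(trimethylsilyl)methyl]trideca-6,10-dienoyl]-1,3-oxazolidin-2-one | BrCC/C=C(\C[Si](C)(C)C)CC/C=C(\C)CCCC(Br)C(=O)N1[C@H](Cc2ccccc2)COC1=O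
F4 | step 7 | (4R)-4-benzyl-3-{[6-bromo-5-(2-bromoethyl)-4a-methyl-6-[(trimethylsilyl)methyl]decahydronaphthalen-1-yl]carbonyl}-1,3-oxazolidin-2-one | C[Si](C)(C)CC1(Br)CC[C@@H]2[C@@H](C(=O)N3[C@H](Cc4ccccc4)COC3=O)CCC[C@@]2(C)[C@@H]1CCBr
F5 | step 7 | (4R)-4-benzyl-3-{[(1S,4aR,5R,8aR)-5-(2-bromoethyl)-4a-methyl-6-methylidenedecahydronaphthalen-1-yl]carbonyl}-1,3-oxazolidin-2-one | C=C1CC[C@@H]2[C@@H](C(=O)N3[C@H](Cc4ccccc4)COC3=O)CCC[C@@]2(C)[C@@H]1CCBr
F6 | step 7 | [(1S,4aR,5R,8aR)-5-(2-bromoethyl)-4a-methyl-6-methylidenedecahydronaphthalen-1-yl]methanol | C=C1CC[C@@H]2[C@@H](CO)CCC[C@@]2(C)[C@@H]1CCBr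
F7 | step 8 | (1S,4aR,5R,8aR)-5-(2-bromoethyl)-4a-methyl-6-methylidenedecahydronaphthalene-1-carboxylic acid | C=C1CC[C@@H]2[C@@H](C(=O)O)CCC[C@@]2(C)[C@@H]1CCBr
F8 | step 8 | methyl (1S,4aR,5R,8aR)-5-(2-bromoethyl)-4a-methyl-6-methylidenedecahydronaphthalene-1-carboxylate | C=C1CC[C@@H]2[C@@H](C(=O)OC)CCC[C@@]2(C)[C@@H]1CCBr
F9 | step 8 | methyl (1R,4aS,5R,8aS)-5-(2-bromoethyl)-1,4a-dimethyl-6-methylidenedecahydronaphthalene-1-carboxylate | C=C1CC[C@@H]2[C@](C)(C(=O)OC)CCC[C@@]2(C)[C@@H]1CCBr
F10 | step 11 | [(1R,4aS,5R,8aS)-5-[2-(bromozincio)ethyl]-1,4a-dimethyl-6-methylidenedecahydronaphthalen-1-yl]methyl acetate | C=C1CC[C@@H]2[C@](C)(COC(C)=O)CCC[C@@]2(C)[C@@H]1CC[Zn]Br
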